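## Analysis of the target

15-Keto-PGF2α (25) is a cyclopentane with four contiguous stereocentres, C8 (R), C9 (S), C11 (R) and C12 (R), and two chains. The hydroxyls at C9 and C11 and the seven-carbon acid chain at C8 lie on the α face, and the eight-carbon chain at C12 lies on the β face. C8/C12 and C11/C12 are therefore trans and C8/C9 cis. The upper chain holds a (Z)-C5=C6 alkene and the free acid. The lower chain is an (E)-enone, C13=C14–C15=O, with no stereocentre of its own. The sensitive points are the enone (conjugate addition, γ-deprotonation at C12), the cis alkene, and any 9-oxo-11-hydroxy intermediate, which loses water easily. The synthesis is hard for two reasons: four adjacent centres sit on a flexible five-membered ring, and the ring oxygen at C9 must pass through a ketone while C15 has to end as one. The strategy rests on C8 and C12, which are adjacent, trans, and each carry a chain. C8 maps onto the β-carbon of a nitroalkene that already bears C1–C7, and C12 onto the α-carbon of a 1,4-dialdehyde whose formyl group is C13. The nitro carbon becomes C9 and the CH2–CHO tail of the dialdehyde becomes C11 and C10, so a Michael addition followed by a Henry reaction closes the ring C8–C9–C10–C11–C12.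

## Retrosynthetic reasoning

**C15 oxidation level (25 ⇒ 24).** The C15 carbonyl is made last. One step back it is the allylic carbinol of 24, the only one of the three alcohols that an allylic-selective oxidant attacks. Keeping C15 as an sp3 carbon from 15 to 24 (silylated from 19 to 22) is what allows the ring to be oxidised and reduced without competition from the side chain.

**C9–H (24 ⇒ 23 ⇒ 22 ⇒ 21).** The C9 carbinol is taken back to ketone 21. The α-oriented C8 chain screens the α face, so a bulky hydride must enter from the β face and the hydroxyl ends cis to that chain. Ester cleavage and desilylation (24 ⇒ 23 ⇒ 22) are placed between this reduction and the final oxidation, so that no base meets the finished enone.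

**C11–O (21 ⇒ 20 ⇒ 19 ⇒ 18).** The C11 hydroxyl is traced through the C10–O bond of epoxy ketone 20 back to the C10=C11 alkene of enone 19, the silyl ether of 18. The forward sequence has to add peroxide to C11 anti to the C12 chain and then cleave only the bond at the α-carbon.

**C9=O and C10=C11 (18 ⇒ 16 ⇒ 15).** The enone of 18 is the unmasked form of nitroalkene 16, which is the dehydration product of nitro alcohol 15. This pair of steps moves the oxygen that the annulation must place at C10 onto C9 and opens C11 for oxygenation. It also erases the C9 and C10 centres of 15, whose configuration therefore never matters.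

**C13=C14 (15 ⇒ 14 ⇒ 12 + 13).** The lower chain is cut at the alkene into aldehyde 12 and ketophosphonate 13, an (E)-selective olefination on a formyl group that the annulation delivers directly. The C15 ketone of 14 is reduced at once so that it stays out of the way.

**C9–C10 and C8–C12 (12 ⇒ 11 ⇒ 8 + 10).** Opening the ring at C9–C10 (retro-Henry) gives dialdehyde 11, and cutting C8–C12 (retro-Michael) gives nitrodiene 8 and dialdehyde 10. No other pair of cuts releases two achiral fragments that already contain both chains' attachment points. The forward step must fix C8 by catalyst control and let C12 settle trans.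

**Fragments (8 ⇒ 7 ⇒ 5 + 6; 5 ⇒ 4 ⇒ 3 ⇒ 1 + 2; 10 ⇒ 9).** The nitroalkene is cut at C8=C9 into aldehyde 5 and nitromethane 6 by way of nitro alcohol 7. The (Z)-alkene of 5 is cut at C5=C6 into phosphonium salt 1 and aldehyde 2. Dialdehyde 10 comes from its cyclic bis-acetal 9.

## Alternatives that were turned down

**Alternative 1:** The C11–O bond and the C13=C14 alkene are retro-formed into a C11–C13 σ-bond, that is, a cyclopropane spanning C11, C12 and C13, with a 14,15-epoxide on the side chain (A2). In the forward key step, acid opens the epoxide of A2 at C14. The resulting cyclopropylcarbinyl cation relays the charge to C11 as the C11–C13 bond becomes the (E)-alkene, and the aqueous medium is captured at C11 from the α face, giving lactone diol A1.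
- For it: one step installs the oxygen on the correct carbon, C11, together with the trans alkene. The chosen route is weaker here, since it places oxygen at C10 and needs three steps to move it.
- Also for it: the C15 epimer mixture in A1 does no harm for this target, because C15 ends as a ketone.
- Against it: A2 needs its own multi-step enantioselective synthesis (cyclopropane, lactone, side chain, epoxide), and the cationic manifold can also leak to cyclobutyl, 11β and unrearranged diol products.
- Against it: after A1 the acid chain must still be added through lactol formation and a Wittig reaction with 1, under protection of two hydroxyls, followed by the oxidation of step 18.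
- Comparison: the count is no shorter than the chosen route, and the chosen route builds the ring and both chain-bearing centres catalytically from achiral pieces.

**Alternative 2:** The lactone C9–O bond is cut back to a cyclobutanone by a retro-Baeyer–Villiger step. In the forward key step, a cyclohexanone monooxygenase oxidises racemic ketone A3 aerobically; the (1R,5S) enantiomer gives lactone A4 by migration of the ring-fusion carbon with retention.
- For it: A3 is cheap, and everything after A4 is the textbook lactone route. In reliability of the individual steps this alternative is stronger than the chosen one.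
- Against it: the enzyme sends the other enantiomer along a different regiochemical course, so at most half of A3 becomes A4. Fermentation or isolated enzyme with cofactor recycling is also required.
- Against it: A4 carries two stereocentres and neither chain. C11, C12, the lower chain (with 13), the same masking of C15, lactone reduction and the Wittig reaction with 1 all remain, so the sequence is longer and fully linear.
- Comparison: the chosen route spends its risk in one step but arrives there with the acid chain already in place and without a resolution.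

**Alternative 3:** All ring bonds are cut back to the polyene acid A5. In the forward key step, ovine prostaglandin H synthase (cyclooxygenase 1) performs a double dioxygenation of A5, forming C8–C12, both endoperoxide C–O bonds and the C15–O bond to give A6.
- For it: reduction of both peroxide groups of A6 would give 24, and step 18 would finish the synthesis. In step count and in stereocontrol this cannot be matched, and it is clearly superior on both points.
- Against it: A6 is a short-lived endoperoxide that rearranges and fragments in the buffer in which it forms.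
- Against it: the enzyme inactivates itself after limited turnover, and its peroxidase site must be held back to stop at A6.
- Against it: the protein is not a shelf reagent, so the method gives analytical to milligram amounts.
- Comparison: the chosen route is far longer, but every intermediate is stable, control comes from reagents, and the scale is limited only by chromatography.

Key step: step 7

Remark on the chemistry: C15 is carried as the single (15S) carbinol for ease of handling, although either epimer would serve. Compound 12 is written as the expected all-trans isomer; other C9/C10 epimers would converge in steps 10 and 11.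

## Route

Step 1
Reactants: 1 (4-carboxybutyl)triphenylphosphonium bromide; 2 3-[(tert-butyldimethylsilyl)oxy]propanal
Product: 3 (5Z)-8-[(tert-butyldimethylsilyl)oxy]oct-5-enoic acid
Conditions: NaN(SiMe3)2 (2.1 equiv), THF, 0 °C; then 2, −78 °C to rt; 1 M HCl work-up
Reagents that add atoms: none
Why: Wittig olefination of a non-stabilised ylide generated with a sodium base is kinetically Z-selective through the cis-oxaphosphetane; the second equivalent of base only forms the carboxylate.

Step 2
Reactants: 3
Product: 4 methyl (5Z)-8-hydroxyoct-5-enoate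
Conditions: HCl (1.25 M in MeOH), rt
Reagents that add atoms: methanol, CO
Why: Fischer esterification and acid methanolysis of the primary silyl ether run in the same medium; the isolated cis alkene is inert to dilute methanolic acid.

Step 3
Reactants: 4
Product: 5 methyl (5Z)-8-oxooct-5-enoate
Conditions: Dess–Martin periodinane, NaHCO3, CH2Cl2, 0 °C; used at once
Reagents that add atoms: none
Why: Dess–Martin oxidation is fast and non-basic, the usual way to a (Z)-alk-3-enal without migration of the alkene into conjugation.

Step 4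
Reactants: 5; 6 nitromethane
Product: 7 methyl (5Z)-8-hydroxy-9-nitronon-5-enoate (racemic)
Conditions: MeNO2 (10 equiv), Et3N (0.1 equiv), THF, 0 °C
Reagents that add atoms: none
Why: Henry reaction; the excess of nitromethane buffers the amine and should trap the aldehyde faster than it enolises, as in the usual preparation of nitrated skipped dienes from (Z)-alk-3-enals. The new carbinol centre is racemic and is removed in step 5.

Step 5
Reactants: 7
Product: 8 methyl (5Z,8E)-9-nitronona-5,8-dienoate
Conditions: DCC (1.2 equiv), CuCl (5 mol %), Et2O, rt; filtered and used the same day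
Reagents that add atoms: none
Why: CuCl-catalysed addition of the alcohol to the carbodiimide and intramolecular elimination dehydrate nitroaldols under neutral conditions, giving the more stable (E)-nitroalkene without exposing the doubly allylic C7 methylene to base.

Step 6
Reactants: 9 2,5-dimethoxytetrahydrofuran
Product: 10 succinaldehyde (butanedial)
Conditions: H2O, 90 °C, MeOH distilled off; CH2Cl2 extraction, short-path distillation; used fresh
Reagents that add atoms: water, O
Why: Hydrolysis of the cyclic bis-acetal is driven by removal of methanol; the dialdehyde oligomerises on standing and is therefore made directly before use.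

Step 7
Reactants: 8; 10
Product: 12 methyl (5Z)-7-[(1R,2S,3S,5S)-5-formyl-3-hydroxy-2-nitrocyclopentyl]hept-5-enoate, via Michael adduct 11 (not isolated)
Conditions: (S)-2-[diphenyl(trimethylsilyloxy)methyl]pyrrolidine (10 mol %), 4-nitrophenol (10 mol %), 10 (3 equiv), MeCN, 0 °C to rt; then i-Pr2NEt (1.5 equiv), 0 °C
Reagents that add atoms: none
Why: The pyrrolidine condenses with one formyl group of 10 to the (E)-enamine, whose face next to the diphenyl(silyloxy)methyl group is blocked; its α-carbon (C12) attacks the β-carbon (C8) of 8 through a synclinal open transition state, forming C8–C12 and, after hydrolysis, the syn adduct 11. The closest known reaction type is the diarylprolinol silyl ether catalysed Michael addition of aldehydes, this dialdehyde included, to β-alkyl nitroalkenes with Henry closure in the same pot, known for saturated nitroalkenes; 8 differs only in its remote (Z)-alkene. i-Pr2NEt then deprotonates C9 and the nitronate carbon adds to the second formyl carbon C10, a 5-(enolexo)-exo-trig closure that gives the cyclopentane C8–C9–C10–C11–C12. C8 (R) is set by the catalyst alone, through the open enamine face and the (E) geometry of 8. C12 is formed with the formyl group cis to the C8 chain, but as an enolisable α-formyl centre it equilibrates under the amine base to the trans arrangement of 12. C9 and C10 arise under thermodynamic control (reversible Henry reaction, epimerisable nitro-bearing carbon) and are expected all-trans; both are erased in steps 10 and 11. The step needs the Michael addition to outrun self-aldol reaction of 10 and any base-induced shift of the C8=C9 bond of 8 towards C7; excess 10, the acidic co-catalyst and adding the tertiary amine only after 8 is consumed are meant to secure this.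

Step 8
Reactants: 12; 13 dimethyl (2-oxoheptyl)phosphonate
Product: 14 methyl (5Z)-7-[(1R,2S,3S,5R)-3-hydroxy-2-nitro-5-[(1E)-3-oxooct-1-en-1-yl]cyclopentyl]hept-5-enoate
Conditions: LiCl, i-Pr2NEt, MeCN, 0 °C to rt
Reagents that add atoms: none
Why: Horner–Wadsworth–Emmons olefination of a β-ketophosphonate under mild LiCl/amine conditions is (E)-selective and tolerates the base-sensitive nitroaldol; C12 already sits at its trans equilibrium position.

Step 9
Reactants: 14
Product: 15 methyl (5Z)-7-[(1R,2S,3S,5R)-3-hydroxy-5-[(1E,3S)-3-hydroxyoct-1-en-1-yl]-2-nitrocyclopentyl]hept-5-enoate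
Conditions: (−)-Ipc2BCl (3 equiv), THF, −40 to −20 °C; then MeOH, aq. NaHCO3
Reagents that add atoms: none
Why: Reagent-controlled reduction of the enone carbonyl through a six-membered hydride-transfer transition state should give the (15S)-allylic alcohol; the Lewis acidic, non-basic borane does not provoke retro-Henry opening. C15 is oxidised again in step 18, so this centre only keeps 15 to 24 single isomers.

Step 10
Reactants: 15
Product: 16 methyl (5Z)-7-[(1R,5R)-5-[(1E,3S)-3-hydroxyoct-1-en-1-yl]-2-nitrocyclopent-2-en-1-yl]hept-5-enoate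
Conditions: acidic Al2O3, ClCH2CH2Cl, 60 °C
Reagents that add atoms: none
Why: Dehydration of the β-nitro alcohol (E1cB through the nitronate) forms the conjugated nitroalkene C9=C10 and removes the two provisional centres; the C15 alcohol has no such pathway.

Step 11
Reactants: 16
Product: 18 methyl (5Z)-7-[(1R,2S)-2-[(1E,3S)-3-hydroxyoct-1-en-1-yl]-5-oxocyclopent-3-en-1-yl]hept-5-enoate, via allylic nitro isomer 17 (not isolated)
Conditions: DABCO (2 equiv), O2 (1 atm), MeCN, 0 °C to rt
Reagents that add atoms: dioxygen, O=O
Why: The base removes a C11 proton and moves the double bond to C10=C11 (17 and its nitronate); the nitronate carbon C9 is oxygenated and collapses with loss of nitrite, an aerobic Nef reaction that gives the cyclopent-2-enone. The mild amine base should leave C8 and C12 alone.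

Step 12
Reactants: 18
Product: 19 methyl (5Z)-7-[(1R,2S)-2-[(1E,3S)-3-[(tert-butyldiphenylsilyl)oxy]oct-1-en-1-yl]-5-oxocyclopent-3-en-1-yl]hept-5-enoate
Conditions: t-BuPh2SiCl, imidazole, DMF, 0 °C to rt
Reagents that add atoms: tert-butyl(chloro)diphenylsilane, CC(C)(C)[Si](Cl)(c1ccccc1)c1ccccc1
Why: Standard silylation of the secondary allylic alcohol; the bulky aryl silyl ether protects C15 through steps 13 to 15 and adds bulk over the β face of the ring.

Step 13
Reactants: 19
Product: 20 methyl (5Z)-7-[(1S,2R,3R,5S)-2-[(1E,3S)-3-[(tert-butyldiphenylsilyl)oxy]oct-1-en-1-yl]-4-oxo-6-oxabicyclo[3.1.0]hexan-3-yl]hept-5-enoate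
Conditions: 30% H2O2, NaOH (0.3 equiv), MeOH, −40 °C
Reagents that add atoms: hydrogen peroxide, OO
Why: Nucleophilic (Weitz–Scheffer) epoxidation of the cyclopentenone; hydroperoxide should add to C11 anti to the β-oriented C12 chain, whose reach is extended by the silyl ether, so that the 10α,11α-epoxide predominates.

Step 14
Reactants: 20
Product: 21 methyl (5Z)-7-[(1R,2R,3R)-2-[(1E,3S)-3-[(tert-butyldiphenylsilyl)oxy]oct-1-en-1-yl]-3-hydroxy-5-oxocyclopentyl]hept-5-enoate
Conditions: Zn dust, NH4Cl, MeOH/H2O, rt
Reagents that add atoms: none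
Why: Two-electron reduction of the α,β-epoxy ketone cleaves only the C10–O bond at the α-carbon and leaves the C11 oxygen with its α (R) configuration; the near-neutral medium avoids β-elimination of the new hydroxyl.

Step 15
Reactants: 21
Product: 22 methyl (5Z)-7-[(1R,2R,3R,5S)-2-[(1E,3S)-3-[(tert-butyldiphenylsilyl)oxy]oct-1-en-1-yl]-3,5-dihydroxycyclopentyl]hept-5-enoate
Conditions: LiBH(s-Bu)3 (2.5 equiv), THF, −78 °C; then aq. NH4Cl
Reagents that add atoms: none
Why: The bulky trialkylborohydride should attack the C9 ketone from the β face, away from the adjacent α-oriented C8 chain, giving the 9α (S) alcohol, as in known reductions of E-type to F-type prostaglandins.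

Step 16
Reactants: 22
Product: 23 methyl (5Z)-7-[(1R,2R,3R,5S)-3,5-dihydroxy-2-[(1E,3S)-3-hydroxyoct-1-en-1-yl]cyclopentyl]hept-5-enoate
Conditions: Bu4NF, THF, rt; then aq. NH4Cl
Reagents that add atoms: none
Why: Fluoride cleaves the silyl ether; nothing else in the triol ester is fluoride-sensitive.

Step 17
Reactants: 23
Product: 24 (5Z)-7-[(1R,2R,3R,5S)-3,5-dihydroxy-2-[(1E,3S)-3-hydroxyoct-1-en-1-yl]cyclopentyl]hept-5-enoic acid (PGF2α)
Conditions: LiOH, THF/H2O, rt; then 1 M HCl to pH 4
Reagents that add atoms: lithium hydroxide, [Li+].[OH-]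
Why: Saponification of the methyl ester is done before the enone exists, so that hydroxide never meets the γ-epimerisable C12 of the final product.

Step 18
Reactants: 24
Product: 25 (5Z)-7-[(1R,2R,3R,5S)-3,5-dihydroxy-2-[(1E)-3-oxooct-1-en-1-yl]cyclopentyl]hept-5-enoic acid (15-keto-PGF2α)
Conditions: DDQ (1.2 equiv), 1,4-dioxane, rt
Reagents that add atoms: none
Why: DDQ oxidises allylic alcohols by hydride abstraction and leaves the saturated C9 and C11 carbinols alone, so only C15 becomes a ketone; the alkenes and the four ring centres are not involved.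

## Compound list

1 | (4-carboxybutyl)triphenylphosphonium bromide | OC(=O)CCCC[P+](c1ccccc1)(c1ccccc1)c1ccccc1.[Br-] | starting material
2 | 3-[(tert-butyldimethylsilyl)oxy]propanal | O=CCCO[Si](C)(C)C(C)(C)C | starting material
3 | (5Z)-8-[(tert-butyldimethylsilyl)oxy]oct-5-enoic acid | OC(=O)CCC/C=C\CCO[Si](C)(C)C(C)(C)C | intermediate
4 | methyl (5Z)-8-hydroxyoct-5-enoate | COC(=O)CCC/C=C\CCO | intermediate
5 | methyl (5Z)-8-oxooct-5-enoate | COC(=O)CCC/C=C\CC=O | intermediate
6 | nitromethane | C[N+](=O)[O-] | starting material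
7 | methyl (5Z)-8-hydroxy-9-nitronon-5-enoate (racemic) | COC(=O)CCC/C=C\CC(O)C[N+](=O)[O-] | intermediate
8 | methyl (5Z,8E)-9-nitronona-5,8-dienoate | COC(=O)CCC/C=C\C/C=C/[N+](=O)[O-] | intermediate
9 | 2,5-dimethoxytetrahydrofuran (cis/trans mixture) | COC1CCC(OC)O1 | starting material
10 | succinaldehyde (butanedial) | O=CCCC=O | intermediate
11 | methyl (5Z,8R,9R)-9-formyl-8-(nitromethyl)-11-oxoundec-5-enoate (syn Michael adduct, not isolated) | O=C[C@H](CC=O)[C@@H](C/C=C\CCCC(=O)OC)C[N+](=O)[O-] | intermediate
12 | methyl (5Z)-7-[(1R,2S,3S,5S)-5-formyl-3-hydroxy-2-nitrocyclopentyl]hept-5-enoate (expected all-trans isomer) | O=C[C@@H]1[C@@H](C/C=C\CCCC(=O)OC)[C@H]([N+](=O)[O-])[C@@H](O)C1 | intermediate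
13 | dimethyl (2-oxoheptyl)phosphonate | CCCCCC(=O)CP(=O)(OC)OC | starting material
14 | methyl (5Z)-7-[(1R,2S,3S,5R)-3-hydroxy-2-nitro-5-[(1E)-3-oxooct-1-en-1-yl]cyclopentyl]hept-5-enoate | CCCCCC(=O)/C=C/[C@@H]1[C@@H](C/C=C\CCCC(=O)OC)[C@H]([N+](=O)[O-])[C@@H](O)C1 | intermediate
15 | methyl (5Z)-7-[(1R,2S,3S,5R)-3-hydroxy-5-[(1E,3S)-3-hydroxyoct-1-en-1-yl]-2-nitrocyclopentyl]hept-5-enoate | CCCCC[C@H](O)/C=C/[C@@H]1[C@@H](C/C=C\CCCC(=O)OC)[C@H]([N+](=O)[O-])[C@@H](O)C1 | intermediate
16 | methyl (5Z)-7-[(1R,5R)-5-[(1E,3S)-3-hydroxyoct-1-en-1-yl]-2-nitrocyclopent-2-en-1-yl]hept-5-enoate | CCCCC[C@H](O)/C=C/[C@@H]1[C@@H](C/C=C\CCCC(=O)OC)C([N+](=O)[O-])=CC1 | intermediate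
17 | methyl (5Z)-7-[(1R,5R)-5-[(1E,3S)-3-hydroxyoct-1-en-1-yl]-2-nitrocyclopent-3-en-1-yl]hept-5-enoate (C9 epimers, not isolated) | CCCCC[C@H](O)/C=C/[C@H]1C=CC([N+](=O)[O-])[C@@H]1C/C=C\CCCC(=O)OC | intermediate
18 | methyl (5Z)-7-[(1R,2S)-2-[(1E,3S)-3-hydroxyoct-1-en-1-yl]-5-oxocyclopent-3-en-1-yl]hept-5-enoate (PGA2 methyl ester) | CCCCC[C@H](O)/C=C/[C@H]1C=CC(=O)[C@@H]1C/C=C\CCCC(=O)OC | intermediate
19 | methyl (5Z)-7-[(1R,2S)-2-[(1E,3S)-3-[(tert-butyldiphenylsilyl)oxy]oct-1-en-1-yl]-5-oxocyclopent-3-en-1-yl]hept-5-enoate | CCCCC[C@H](O[Si](c1ccccc1)(c1ccccc1)C(C)(C)C)/C=C/[C@H]1C=CC(=O)[C@@H]1C/C=C\CCCC(=O)OC | intermediate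
20 | methyl (5Z)-7-[(1S,2R,3R,5S)-2-[(1E,3S)-3-[(tert-butyldiphenylsilyl)oxy]oct-1-en-1-yl]-4-oxo-6-oxabicyclo[3.1.0]hexan-3-yl]hept-5-enoate (10α,11α-epoxide) | CCCCC[C@H](O[Si](c1ccccc1)(c1ccccc1)C(C)(C)C)/C=C/[C@H]1[C@@H]2O[C@@H]2C(=O)[C@@H]1C/C=C\CCCC(=O)OC | intermediate
21 | methyl (5Z)-7-[(1R,2R,3R)-2-[(1E,3S)-3-[(tert-butyldiphenylsilyl)oxy]oct-1-en-1-yl]-3-hydroxy-5-oxocyclopentyl]hept-5-enoate | CCCCC[C@H](O[Si](c1ccccc1)(c1ccccc1)C(C)(C)C)/C=C/[C@H]1[C@H](O)CC(=O)[C@@H]1C/C=C\CCCC(=O)OC | intermediate
22 | methyl (5Z)-7-[(1R,2R,3R,5S)-2-[(1E,3S)-3-[(tert-butyldiphenylsilyl)oxy]oct-1-en-1-yl]-3,5-dihydroxycyclopentyl]hept-5-enoate | CCCCC[C@H](O[Si](c1ccccc1)(c1ccccc1)C(C)(C)C)/C=C/[C@@H]1[C@@H](C/C=C\CCCC(=O)OC)[C@@H](O)C[C@H]1O | intermediate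
23 | methyl (5Z)-7-[(1R,2R,3R,5S)-3,5-dihydroxy-2-[(1E,3S)-3-hydroxyoct-1-en-1-yl]cyclopentyl]hept-5-enoate (PGF2α methyl ester) | CCCCC[C@H](O)/C=C/[C@@H]1[C@@H](C/C=C\CCCC(=O)OC)[C@@H](O)C[C@H]1O | intermediate
24 | (5Z)-7-[(1R,2R,3R,5S)-3,5-dihydroxy-2-[(1E,3S)-3-hydroxyoct-1-en-1-yl]cyclopentyl]hept-5-enoic acid (PGF2α) | CCCCC[C@H](O)/C=C/[C@@H]1[C@@H](C/C=C\CCCC(=O)O)[C@@H](O)C[C@H]1O | intermediate
25 | (5Z)-7-[(1R,2R,3R,5S)-3,5-dihydroxy-2-[(1E)-3-oxooct-1-en-1-yl]cyclopentyl]hept-5-enoic acid (15-keto-PGF2α) | CCCCCC(=O)/C=C/[C@@H]1[C@@H](C/C=C\CCCC(=O)O)[C@@H](O)C[C@H]1O | target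

## Step count and least certain steps

Total: 18 steps. Longest linear sequence: 17 steps (steps 1 to 5 and 7 to 18, from 1); step 6 is a one-step side branch. Steps 7 and 8 can be run in one pot.

**Step 7 (key step).** The C7 methylene of 8 is flanked by the nitrovinyl group and the (Z)-alkene. The secondary amine catalyst, or the tertiary amine added later, may remove a C7 proton and shift the C8=C9 double bond into conjugation with C5=C6 before the enamine has added. This would consume the acceptor; self-aldol oligomerisation of 10 would then dominate.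

Fallback, setting out from 2 and 6 and returning at 24: the same ring closure is run on a nitroalkene without the skipped alkene, and C1–C5 are added at the end.
- Henry reaction of 2 with 6 gives 4-[(tert-butyldimethylsilyl)oxy]-1-nitrobutan-2-ol F1, and MsCl/Et3N dehydration gives the (E)-nitroalkene F2, whose γ-methylene is ordinary.
- The conditions of step 7 with 10 give the cyclopentane aldehyde F3.
- The reagents of steps 8 to 15 then give in turn the enone F4, the (15S)-alcohol F5, the nitrocyclopentene F6, the cyclopentenone F7, its 15-silyl ether F8, the α-epoxide F9, the 11-hydroxy ketone F10 and the 9α,11α-diol F11.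
- PPTS in MeOH frees the primary alcohol F12.
- TEMPO/PhI(OAc)2 closes it onto the 9α-hydroxyl as the γ-lactone F13, and i-Bu2AlH at −78 °C gives the lactol F14.
- A Wittig reaction with the ylide of 1 (KOt-Bu, THF) installs C1–C5 with the (Z)-alkene as the 15-silylated acid F15, and Bu4NF returns to 24.

**Step 4.** The α-protons of 5 are both allylic and next to the carbonyl. Amine-induced enolisation may move the (Z)-alkene into conjugation with the aldehyde faster than the nitronate adds.

Fallback, setting out from 1 and returning at 7: the route never passes through a β,γ-unsaturated aldehyde.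
- The ylide of 1 is combined with commercial (2,2-dimethyl-1,3-dioxolan-4-yl)acetaldehyde (racemic material suffices) to give (5Z)-7-(2,2-dimethyl-1,3-dioxolan-4-yl)hept-5-enoic acid F16.
- Methanolic HCl esterifies and unmasks the diol, giving methyl (5Z)-8,9-dihydroxynon-5-enoate F17.
- I2/PPh3/imidazole at 0 °C converts the primary hydroxyl into the iodide, methyl (5Z)-8-hydroxy-9-iodonon-5-enoate F18.
- AgNO2 in Et2O displaces iodide to give 7.

**Step 13.** Facial selectivity may be poor: hydroperoxide addition at C11 is reversible, and closure to the β-epoxide can compete, because only the neighbouring C12 chain and the remote silyl ether differentiate the faces.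

Fallback, setting out from 19 and returning at 21: conjugate borylation (B2pin2, CuCl, NaOt-Bu, a bisphosphine, MeOH, THF) places boron at C11 anti to the C12 chain, giving the β-boryl ketone F19. NaBO3 then oxidises the C–B bond with retention to 21, which bypasses 20 and step 14.

**Step 15.** The free 11-hydroxyl is deprotonated by the hydride. The resulting alkoxide may trigger β-elimination towards the enone, or direct hydride delivery and erode the α-selectivity at C9.

Fallback, setting out from 21 and returning at 23: Et3SiCl/imidazole gives the 11-O-triethylsilyl ether F20, LiBH(s-Bu)3 reduces it to the 9α-alcohol F21, and Bu4NF removes both silyl groups.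

## Further compounds

F1 | step 7 | 4-[(tert-butyldimethylsilyl)oxy]-1-nitrobutan-2-ol (racemic) | [O-][N+](=O)CC(O)CCO[Si](C)(C)C(C)(C)C
F2 | step 7 | tert-butyldimethyl{[(3E)-4-nitrobut-3-en-1-yl]oxy}silane | [O-][N+](=O)/C=C/CCO[Si](C)(C)C(C)(C)C
F3 | step 7 | analogue of 12 with a 2-[(tert-butyldimethylsilyl)oxy]ethyl group at C8 | O=C[C@@H]1[C@@H](CCO[Si](C)(C)C(C)(C)C)[C@H]([N+](=O)[O-])[C@@H](O)C1
F4 | step 7 | analogue of 14 with a 2-[(tert-butyldimethylsilyl)oxy]ethyl group at C8 | CCCCCC(=O)/C=C/[C@@H]1[C@@H](CCO[Si](C)(C)C(C)(C)C)[C@H]([N+](=O)[O-])[C@@H](O)C1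
F5 | step 7 | analogue of 15 with a 2-[(tert-butyldimethylsilyl)oxy]ethyl group at C8 | CCCCC[C@H](O)/C=C/[C@@H]1[C@@H](CCO[Si](C)(C)C(C)(C)C)[C@H]([N+](=O)[O-])[C@@H](O)C1
F6 | step 7 | analogue of 16 with a 2-[(tert-butyldimethylsilyl)oxy]ethyl group at C8 | CCCCC[C@H](O)/C=C/[C@@H]1[C@@H](CCO[Si](C)(C)C(C)(C)C)C([N+](=O)[O-])=CC1
F7 | step 7 | analogue of 18 with a 2-[(tert-butyldimethylsilyl)oxy]ethyl group at C8 | CCCCC[C@H](O)/C=C/[C@H]1C=CC(=O)[C@@H]1CCO[Si](C)(C)C(C)(C)C
F8 | step 7 | analogue of 19 with a 2-[(tert-butyldimethylsilyl)oxy]ethyl group at C8 | CCCCC[C@H](O[Si](c1ccccc1)(c1ccccc1)C(C)(C)C)/C=C/[C@H]1C=CC(=O)[C@@H]1CCO[Si](C)(C)C(C)(C)C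
F9 | step 7 | analogue of 20 with a 2-[(tert-butyldimethylsilyl)oxy]ethyl group at C8 | CCCCC[C@H](O[Si](c1ccccc1)(c1ccccc1)C(C)(C)C)/C=C/[C@H]1[C@@H]2O[C@@H]2C(=O)[C@@H]1CCO[Si](C)(C)C(C)(C)C
F10 | step 7 | analogue of 21 with a 2-[(tert-butyldimethylsilyl)oxy]ethyl group at C8 | CCCCC[C@H](O[Si](c1ccccc1)(c1ccccc1)C(C)(C)C)/C=C/[C@H]1[C@H](O)CC(=O)[C@@H]1CCO[Si](C)(C)C(C)(C)C
F11 | step 7 | analogue of 22 with a 2-[(tert-butyldimethylsilyl)oxy]ethyl group at C8 | CCCCC[C@H](O[Si](c1ccccc1)(c1ccccc1)C(C)(C)C)/C=C/[C@@H]1[C@@H](CCO[Si](C)(C)C(C)(C)C)[C@@H](O)C[C@H]1O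
F12 | step 7 | primary alcohol from F11 (2-hydroxyethyl group at C8) | CCCCC[C@H](O[Si](c1ccccc1)(c1ccccc1)C(C)(C)C)/C=C/[C@@H]1[C@@H](CCO)[C@@H](O)C[C@H]1O
F13 | step 7 | (3aR,4R,5R,6aS)-4-[(1E,3S)-3-[(tert-butyldiphenylsilyl)oxy]oct-1-en-1-yl]-5-hydroxyhexahydro-2H-cyclopenta[b]furan-2-one | CCCCC[C@H](O[Si](c1ccccc1)(c1ccccc1)C(C)(C)C)/C=C/[C@@H]1[C@@H](CC(=O)O2)[C@@H]2C[C@H]1O
F14 | step 7 | (3aR,4R,5R,6aS)-4-[(1E,3S)-3-[(tert-butyldiphenylsilyl)oxy]oct-1-en-1-yl]hexahydro-2H-cyclopenta[b]furan-2,5-diol (lactol, anomers) | CCCCC[C@H](O[Si](c1ccccc1)(c1ccccc1)C(C)(C)C)/C=C/[C@@H]1[C@@H](CC(O)O2)[C@@H]2C[C@H]1O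
F15 | step 7 | (5Z)-7-[(1R,2R,3R,5S)-2-[(1E,3S)-3-[(tert-butyldiphenylsilyl)oxy]oct-1-en-1-yl]-3,5-dihydroxycyclopentyl]hept-5-enoic acid | CCCCC[C@H](O[Si](c1ccccc1)(c1ccccc1)C(C)(C)C)/C=C/[C@@H]1[C@@H](C/C=C\CCCC(=O)O)[C@@H](O)C[C@H]1O
F16 | step 4 | (5Z)-7-(2,2-dimethyl-1,3-dioxolan-4-yl)hept-5-enoic acid (racemic) | OC(=O)CCC/C=C\CC1COC(C)(C)O1
F17 | step 4 | methyl (5Z)-8,9-dihydroxynon-5-enoate (racemic) | COC(=O)CCC/C=C\CC(O)CO
F18 | step 4 | methyl (5Z)-8-hydroxy-9-iodonon-5-enoate (racemic) | COC(=O)CCC/C=C\CC(O)CI
F19 | step 13 | analogue of 21 with a 4,4,5,5-tetramethyl-1,3,2-dioxaborolan-2-yl group in place of the 11α-hydroxyl | CCCCC[C@H](O[Si](c1ccccc1)(c1ccccc1)C(C)(C)C)/C=C/[C@H]1[C@H](B2OC(C)(C)C(C)(C)O2)CC(=O)[C@@H]1C/C=C\CCCC(=O)OC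
F20 | step 15 | 11-O-triethylsilyl ether of 21 | CCCCC[C@H](O[Si](c1ccccc1)(c1ccccc1)C(C)(C)C)/C=C/[C@H]1[C@H](O[Si](CC)(CC)CC)CC(=O)[C@@H]1C/C=C\CCCC(=O)OC
F21 | step 15 | 11-O-triethylsilyl ether of 22 | CCCCC[C@H](O[Si](c1ccccc1)(c1ccccc1)C(C)(C)C)/C=C/[C@@H]1[C@@H](C/C=C\CCCC(=O)OC)[C@@H](O)C[C@H]1O[Si](CC)(CC)CC
A1 | alternative 1 | (3aR,4R,5R,6aS)-5-hydroxy-4-[(1E)-3-hydroxyoct-1-en-1-yl]hexahydro-2H-cyclopenta[b]furan-2-one (C15 epimers) | CCCCCC(O)/C=C/[C@@H]1[C@@H](CC(=O)O2)[C@@H]2C[C@H]1O
A2 | alternative 1 | γ-lactone (C9–O, C6 carbonyl) fused to the cyclopentane, with a β-face C11–C12–C13 cyclopropane bearing an endo 3-pentyloxiran-2-yl group at C13 (epoxide isomers) | CCCCCC1OC1[C@@H]3[C@H]4[C@@H]3C[C@@H]5OC(=O)C[C@H]45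
A3 | alternative 2 | bicyclo[3.2.0]hept-2-en-6-one, used as the racemate ((1R,5S) enantiomer drawn) | C1=C[C@@H](CC2=O)[C@@H]2C1
A4 | alternative 2 | (1S,5R)-2-oxabicyclo[3.3.0]oct-6-en-3-one | C1=C[C@@H](CC(=O)O2)[C@@H]2C1
A5 | alternative 3 | arachidonic acid, (5Z,8Z,11Z,14Z)-icosa-5,8,11,14-tetraenoic acid | CCCCC/C=C\C/C=C\C/C=C\C/C=C\CCCC(=O)O
A6 | alternative 3 | prostaglandin G2 (15S-hydroperoxy 9α,11α-endoperoxide) | CCCCC[C@H](OO)/C=C/[C@@H]1[C@@H](C/C=C\CCCC(=O)O)[C@@H](OO2)C[C@H]12
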